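# Proposed synthesis of [(2S,3R,4R)-2-(3,4-dihydroxyphenyl)-4-(4-hydroxy-3-methoxybenzyl)oxolan-3-yl]methyl acetate by way of a furan-derived cyclopropane

Target numbering is used throughout: O1, C2 (catechol), C3 (acetoxymethyl), C4 (guaiacylmethyl), C5 (CH2).

## The problem

The target is a lariciresinol-type lignan: a tetrahydrofuran carrying a 3,4-dihydroxyphenyl group at C2, an acetoxymethyl group at C3 and a 4-hydroxy-3-methoxybenzyl group at C4, with C5 an unsubstituted methylene. The three stereocentres are contiguous, (2S,3R,4R). The aryl group is trans to the acetoxymethyl group, and the acetoxymethyl group is cis to the benzyl group. The 2,3-trans relation is the thermodynamic one and can be relayed from C3. The 3,4-cis relation is contra-thermodynamic and has to be set kinetically, again from C3, so C3 is the controlling centre and must be fixed in absolute terms. The C2–O1 bond is a benzylic ether para to an oxygen substituent, so acid can ionise it (epimerisation, ring opening) and hydrogenolysis can cleave it. The catechol is oxidised easily, and the single aliphatic acetate must be placed in the presence of three phenols and survive their unmasking. The enabling feature is that C2, C3 and the acetoxymethyl carbon are three contiguous carbons that map onto C3, C4 and C5 of methyl furan-2-carboxylate, while C4 and C5 map onto the carbene carbon and ester carbon of a diazoacetate. A cyclopropane fused to that furan is therefore a latent trans-γ-aryl-β-formyl-γ-butyrolactone.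

## Retrosynthesis

**Unmasking (23 ⇐ 22 ⇐ 21 ⇐ 20).** The three O–benzyl bonds of 22 are cut last, the acetyl C–O bond of 22 before that (alcohol 21), and the Si–O bond of 20 before that. This order keeps the catechol masked to the end. It also installs the acetate when the primary hydroxyl is the only free one, so no aliphatic-versus-phenolic selectivity is needed. The forward demand is a hydrogenolysis that removes aryl benzyl ethers but spares C2–O1.

**C5 from a carbonyl (20 ⇐ 19 ⇐ 18).** C5 is taken back to the lactone carbonyl of 18, reduced forward through lactol 19. Closing O1–C2 onto a benzylic cation would place C2 under thermodynamic control and expose the electron-rich ring to acid. A Williamson closure of O1–C5 would need a differentiated diol. The lactone avoids both, activates C4 for C–C bond formation, and is what the key step delivers. The forward demand is lactol deoxygenation without ionising C2–O1.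

**The C4 side chain (18 ⇐ 17 ⇐ 15 ⇐ 13 + 14).** The bond from C4 to its benzylic carbon is cut. Direct enolate alkylation would put the benzyl group trans to the C3 substituent, which is the wrong relation. Aldol addition of lactone 13 to O-benzylvanillin 14 (adduct 15), dehydration to benzylidene lactone 17 and hydrogenation anti to the C3 substituent gives the cis relation of 18. The forward demand is a face-selective hydrogenation that leaves benzyl ethers and the benzylic lactone C–O bond alone.

**Adjusting the C3 substituent (13 ⇐ 12 ⇐ 11).** Silyl ether 13 comes from alcohol 12, and 12 from aldehyde 11. The formyl carbon is the future acetoxymethyl carbon. It is reduced at once because the β-formyl lactone is the most fragile compound of the route.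

**Key disconnection (11 ⇐ 8).** The lactone acyl–oxygen bond (O1–C5) is cut, and the methylene carbon (C4) is reconnected to the formyl carbon. This gives cyclopropanol oxalate 8, which holds C2 and C3 in their final configurations. Forward, removing the oxalate triggers retro-aldol cleavage of one cyclopropane bond (cyclopropanol 9, open-chain ester 10) and lactonisation. An intermolecular aldol route to 11 would need a stoichiometric auxiliary and would not give the aldehyde oxidation level directly. The forward demand is that lactonisation outruns retro-aldol loss of the aryl aldehyde and β-elimination.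

**C2–aryl bond (8 ⇐ 4 + 5).** The bond between C2 and the catechol ring is cut to cyclopropanecarbaldehyde 4 and an aryl-metal reagent made from bromide 5 (aryllithium 6, aryltitanium 7). The adjacent cyclopropane stereocentre controls the new carbinol by Felkin–Anh addition. The reagent must ignore the oxalate and the ethyl ester, which is why titanium is chosen.

**The cyclopropane (4 ⇐ 3 ⇐ 1 + 2).** Aldehyde 4 and its oxalate are the two ends of an ozonised enol ether C=C bond, that of bicycle 3. Bicycle 3 is the asymmetric cyclopropanation product of methyl furan-2-carboxylate 1 and ethyl diazoacetate 2. This single catalytic step sets the absolute configuration of the whole molecule, and 3 is crystalline, so its enantiopurity can be upgraded.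

## Roads not taken

**Alternative 1:** Anodic catechol oxidation and cycloetherification. The cut is O1–C2. The precursor is the unprotected (2R,3R)-2-(3,4-dihydroxybenzyl)-3-(4-hydroxy-3-methoxybenzyl)butane-1,4-diol A2. Two-electron anodic oxidation of its catechol and tautomerisation give the para-quinone methide A3. The C5 hydroxyl adds to C2 and gives the deacetyl target A1, which needs only acetylation.
- Merits: the end game is biomimetic, needs no protecting groups and is very short. The catechol oxidises at a lower potential than the guaiacol. Ring size alone picks the right hydroxyl, because the other one would close an oxetane. In these respects it is better than the chosen plan.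
- Weak points: C2 is set by addition to a planar quinone methide, so only the thermodynamic bias from C3 controls it. The guaiacyl ring can attack C2 in a six-membered Friedel–Crafts closure in competition with O-cyclisation. A1 carries the same catechol as A2 and can be oxidised further. The final acetylation must pick one aliphatic hydroxyl among three phenols. A2 itself, with two different aryl groups and two stereocentres, costs a synthesis comparable in length to 8.
- Comparison: the chosen plan is longer (14 steps with protecting-group traffic). Against that it sets each stereocentre by a defined element and keeps the catechol masked until the last step.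

**Alternative 2:** Aryl carbene and enal (4+1). The cuts are O1–C2 and C2–C3. Copper-catalysed decomposition of [3,4-bis(benzyloxy)phenyl]diazomethane A6 in the presence of the Z-enal A5 joins the carbene carbon to the aldehyde oxygen. A 1,5-electrocyclisation then joins it to C3 and gives the 2,3-dihydrofuran A4. Hydrogenation of the enol ether anti to the C3 substituent would set C4.
- Merits: it is the most convergent of the four plans. The ring and all carbons are assembled in one step, and the 3,4-cis relation comes from the same kind of anti hydrogenation that the chosen plan uses.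
- Weak points: A6 is a donor-substituted, non-stabilised diazo compound prone to azine and stilbene formation. Cyclopropanation of the enal C=C bond and epoxide formation compete with the electrocyclisation. The trisubstituted Z-enal A5 isomerises easily. C2 and C3 are created in a pericyclic step that a chiral copper catalyst influences only remotely, so the absolute configuration has no reliable source.
- Comparison: the chosen plan concedes convergence and step count. It gains an absolute configuration fixed in a crystalline, catalytically made cyclopropane 3 and relayed by substrate control.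

**Alternative 3:** Carbonyl ylide (3+2) cycloaddition to a menthyloxy butenolide. The cuts are C2–C3 and C4–C5. Fluoride-induced 1,3-elimination from the α-silyl chloromethyl ether A9 in the presence of (5S)-5-menthyloxyfuran-2(5H)-one A8 adds an O-bridged three-atom unit across the butenolide alkene anti to the menthyloxy group. The product is the cis-fused bicyclic lactone A7 with the aryl group exo.
- Merits: three stereocentres and the ring arise in one step. The 3,4-cis relation comes from the cis ring fusion, which is better than the chosen plan, where this relation depends on a face-selective hydrogenation. The auxiliary is cheap.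
- Weak points: the regiochemistry of an unsymmetrical, non-stabilised dipole adding to the butenolide is not secured, nor is the exo position of the aryl group. After the cycloaddition the acetal carbon must become the guaiacylmethyl group, by aryl-metal addition and benzylic deoxygenation in the presence of the equally benzylic C2–O1 bond. The lactone carbonyl must become the hydroxymethyl group. Telling these two oxidised carbons apart costs several steps.
- Comparison: the step count ends no lower than that of the chosen plan. The chosen plan has one hydrogenation whose facial selectivity must be proven, but its regiochemistry is unambiguous throughout.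

Key step: step 4

## Route

Assumption: the (R,R)-configured isopropyl bis(oxazoline) ligand is taken to give the (1R,5R,6R) cyclopropane 3, the (S,S) ligand being associated with the (1S,5S,6S) series. If the sense were opposite, the antipodal ligand would be used and nothing else changes.

Step 1
Reactants: 1 methyl furan-2-carboxylate; 2 ethyl diazoacetate
Product: 3 6-ethyl 3-methyl (1R,5R,6R)-2-oxabicyclo[3.1.0]hex-3-ene-3,6-dicarboxylate
Conditions: Cu(OTf)2 (1 mol%), (R,R)-iPr-box [2,2'-(propane-2,2-diyl)bis((4R)-4-isopropyl-4,5-dihydrooxazole)] (1.3 mol%), PhNHNH2 (1 mol%), slow addition of 2, CH2Cl2, 0 °C; recrystallisation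
Reagents that add atoms: none
Why: Copper-carbene cyclopropanation, with phenylhydrazine reducing the divalent copper salt to the active monovalent copper complex; the carbene adds to the unsubstituted, more electron-rich C4=C5 bond of the furan with the ester exo, the bis(oxazoline) ligand sets the absolute configuration of all three centres, and crystallisation should upgrade the enantiomeric purity.

Step 2
Reactants: 3 6-ethyl 3-methyl (1R,5R,6R)-2-oxabicyclo[3.1.0]hex-3-ene-3,6-dicarboxylate
Product: 4 methyl (1R,2R,3R)-2-(ethoxycarbonyl)-3-formylcyclopropyl oxalate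
Conditions: O3, CH2Cl2, −78 °C; then Me2S, −78 °C → rt
Reagents that add atoms: ozone, O=[O+][O-]
Why: Ozonolysis with reductive work-up cleaves the enol ether C=C bond, turning one carbon into the aldehyde and the other into the oxalyl carbonyl, so the former ring oxygen ends as a methyl oxalate on the cyclopropanol; the three ring stereocentres are untouched.

Step 3
Reactants: 4 methyl (1R,2R,3R)-2-(ethoxycarbonyl)-3-formylcyclopropyl oxalate; 5 4-bromo-1,2-bis(benzyloxy)benzene
Product: 8 ethyl (1R,2S,3R)-2-{(S)-[3,4-bis(benzyloxy)phenyl](hydroxy)methyl}-3-[(methoxyoxalyl)oxy]cyclopropane-1-carboxylate, via aryllithium 6 (not isolated), via aryltitanium triisopropoxide 7 (not isolated)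
Conditions: 5, n-BuLi, THF, −78 °C; ClTi(OiPr)3, −78 → −40 °C; then 4, −78 → −30 °C; aq. NH4Cl
Reagents that add atoms: n-butyllithium, [Li]CCCC (lithium of 6 only); chlorotitanium triisopropoxide, CC(C)O[Ti](Cl)(OC(C)C)OC(C)C (titanium triisopropoxide unit of 7 only); no reagent atom remains in 8
Why: Bromine–lithium exchange, transmetalation and 1,2-addition of an aryltitanium reagent to an aldehyde; the weakly basic titanium reagent should react with the aldehyde and leave the oxalate and ethyl ester alone. The carbinol centre (target C2) is set by Felkin–Anh control from the adjacent cyclopropane carbon: the aryl group enters anti to the ring bond leading to the oxalate-bearing carbon, on the face remote from the cis-oxalate, giving the (S)-carbinol.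

Step 4
Reactants: 8 ethyl (1R,2S,3R)-2-{(S)-[3,4-bis(benzyloxy)phenyl](hydroxy)methyl}-3-[(methoxyoxalyl)oxy]cyclopropane-1-carboxylate
Product: 11 (2S,3S)-2-[3,4-bis(benzyloxy)phenyl]-5-oxooxolane-3-carbaldehyde, via cyclopropanol 9 (not isolated), via open-chain hydroxy aldehyde ester 10 (not isolated)
Conditions: Ba(OH)2·8H2O (0.55 equiv), MeOH, 0 °C; cold neutralisation, product used crude
Reagents that add atoms: none
Why: Hydroxide cleaves the highly electrophilic methyl oxalate first and frees cyclopropanolate 9, a donor–acceptor cyclopropane in which the oxygen pushes and the vicinal ester pulls. The ring bond between the oxygen-bearing carbon and the ester-bearing carbon therefore breaks in a retro-aldol sense (the bond to the carbinol-bearing carbon has no acceptor and stays), giving the aldehyde and an ester enolate that is protonated to the methylene of 10. The benzylic hydroxyl of 10 then attacks the ethyl ester in a 5-exo-trig acyl substitution, expels ethanol and closes the lactone, which is the O1–C5 bond of the target. The closest known reaction type is the base-induced retro-aldol/lactonisation cascade of furan-derived cyclopropanol oxalates that gives trans-4,5-disubstituted γ-butyrolactones of the paraconic acid family. No stereocentre is created: the carbinol carbon keeps its C–O bond, and the former cyclopropane carbon (target C3) is not part of the breaking bond, so it keeps its configuration; the trans arrangement it delivers is also the thermodynamic one, so enolisation of the new aldehyde should not degrade it. The step needs chemoselectivity (oxalate before ethyl ester), regioselective ring cleavage (fixed by the position of the ester) and lactonisation faster than retro-aldol loss of the aryl aldehyde or β-elimination of the lactone oxygen; substoichiometric base at 0 °C and the intramolecular five-membered closure are expected to secure this.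

Step 5
Reactants: 11 (2S,3S)-2-[3,4-bis(benzyloxy)phenyl]-5-oxooxolane-3-carbaldehyde
Product: 12 (4R,5S)-5-[3,4-bis(benzyloxy)phenyl]-4-(hydroxymethyl)oxolan-2-one
Conditions: NaBH4, MeOH/CH2Cl2, −40 °C; AcOH quench at −40 °C
Reagents that add atoms: none
Why: Chemoselective borohydride reduction of the aldehyde in the presence of the lactone; the cold acidic quench is meant to prevent the primary alkoxide from translactonising onto the ring carbonyl.

Step 6
Reactants: 12 (4R,5S)-5-[3,4-bis(benzyloxy)phenyl]-4-(hydroxymethyl)oxolan-2-one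
Product: 13 (4R,5S)-5-[3,4-bis(benzyloxy)phenyl]-4-{[(tert-butyldiphenylsilyl)oxy]methyl}oxolan-2-one
Conditions: TBDPSCl, imidazole, DMF, 0 °C → rt
Reagents that add atoms: tert-butyl(chloro)diphenylsilane, CC(C)(C)[Si](Cl)(c1ccccc1)c1ccccc1
Why: Standard silylation of a primary alcohol; the bulky, Lewis-acid-tolerant silyl ether blocks translactonisation, survives enolate chemistry and the later BF3 step, and provides the steric bias for step 9.

Step 7
Reactants: 13 (4R,5S)-5-[3,4-bis(benzyloxy)phenyl]-4-{[(tert-butyldiphenylsilyl)oxy]methyl}oxolan-2-one; 14 4-(benzyloxy)-3-methoxybenzaldehyde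
Product: 15 (3R,4R,5S)-3-{[4-(benzyloxy)-3-methoxyphenyl](hydroxy)methyl}-5-[3,4-bis(benzyloxy)phenyl]-4-{[(tert-butyldiphenylsilyl)oxy]methyl}oxolan-2-one (both carbinol epimers)
Conditions: LiN(SiMe3)2, THF, −78 °C; then 14, −78 °C; AcOH quench at −78 °C
Reagents that add atoms: none
Why: Aldol addition of the lithium lactone enolate to an aromatic aldehyde; the electrophile enters anti to the adjacent silyloxymethyl group, and since both new centres are erased in the next step the epimer mixture is carried on.

Step 8
Reactants: 15 (3R,4R,5S)-3-{[4-(benzyloxy)-3-methoxyphenyl](hydroxy)methyl}-5-[3,4-bis(benzyloxy)phenyl]-4-{[(tert-butyldiphenylsilyl)oxy]methyl}oxolan-2-one (both carbinol epimers)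
Product: 17 (3E,4R,5S)-3-[4-(benzyloxy)-3-methoxybenzylidene]-5-[3,4-bis(benzyloxy)phenyl]-4-{[(tert-butyldiphenylsilyl)oxy]methyl}oxolan-2-one, via mesylate 16 (not isolated)
Conditions: MsCl, Et3N, CH2Cl2, 0 °C; then DBU, 0 °C → rt
Reagents that add atoms: methanesulfonyl chloride, CS(=O)(=O)Cl (mesyl group of 16 only; none remains in 17)
Why: Mesylation and E1cB elimination complete the aldol condensation and converge both carbinol epimers on the conjugated benzylidene lactone, the E isomer being expected; the alkene geometry is not critical because only the ring carbon becomes stereogenic on reduction.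

Step 9
Reactants: 17 (3E,4R,5S)-3-[4-(benzyloxy)-3-methoxybenzylidene]-5-[3,4-bis(benzyloxy)phenyl]-4-{[(tert-butyldiphenylsilyl)oxy]methyl}oxolan-2-one
Product: 18 (3R,4R,5S)-3-[4-(benzyloxy)-3-methoxybenzyl]-5-[3,4-bis(benzyloxy)phenyl]-4-{[(tert-butyldiphenylsilyl)oxy]methyl}oxolan-2-one
Conditions: H2 (1 atm), 5% Rh/Al2O3, EtOAc, rt
Reagents that add atoms: none
Why: Heterogeneous syn-hydrogenation of a conjugated trisubstituted alkene; rhodium is chosen because it saturates alkenes with little tendency to hydrogenolyse aryl benzyl ethers or the benzylic lactone C–O bond. The adjacent silyloxymethyl group, held pseudoaxial by allylic strain with the benzylidene aryl group, shields one face, so hydrogen should add to the other and leave the new benzyl group cis to it (target C4, R).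

Step 10
Reactants: 18 (3R,4R,5S)-3-[4-(benzyloxy)-3-methoxybenzyl]-5-[3,4-bis(benzyloxy)phenyl]-4-{[(tert-butyldiphenylsilyl)oxy]methyl}oxolan-2-one
Product: 19 (3R,4R,5S)-3-[4-(benzyloxy)-3-methoxybenzyl]-5-[3,4-bis(benzyloxy)phenyl]-4-{[(tert-butyldiphenylsilyl)oxy]methyl}oxolan-2-ol (both anomers)
Conditions: iBu2AlH, CH2Cl2, −78 °C; aqueous potassium sodium tartrate
Reagents that add atoms: none
Why: Partial reduction of a γ-lactone to the lactol through the stable tetrahedral aluminate at −78 °C; the α-centre is not enolised under these conditions, so the cis relation is kept.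

Step 11
Reactants: 19 (3R,4R,5S)-3-[4-(benzyloxy)-3-methoxybenzyl]-5-[3,4-bis(benzyloxy)phenyl]-4-{[(tert-butyldiphenylsilyl)oxy]methyl}oxolan-2-ol (both anomers)
Product: 20 {[(2S,3R,4R)-4-[4-(benzyloxy)-3-methoxybenzyl]-2-[3,4-bis(benzyloxy)phenyl]oxolan-3-yl]methoxy}(tert-butyl)diphenylsilane
Conditions: Et3SiH, BF3·OEt2, CH2Cl2, −78 → −40 °C
Reagents that add atoms: none
Why: Ionic hydrogenation of a lactol: BF3 generates the cyclic oxocarbenium ion at C5 and the silane reduces it; no stereocentre is formed, and the low temperature is meant to keep the benzylic C2–O1 bond and the silyl ether intact.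

Step 12
Reactants: 20 {[(2S,3R,4R)-4-[4-(benzyloxy)-3-methoxybenzyl]-2-[3,4-bis(benzyloxy)phenyl]oxolan-3-yl]methoxy}(tert-butyl)diphenylsilane
Product: 21 [(2S,3R,4R)-4-[4-(benzyloxy)-3-methoxybenzyl]-2-[3,4-bis(benzyloxy)phenyl]oxolan-3-yl]methanol
Conditions: Bu4NF, THF, 0 °C → rt
Reagents that add atoms: none
Why: Fluoride cleavage of the silyl ether; benzyl ethers and the cyclic ether are inert to fluoride.

Step 13
Reactants: 21 [(2S,3R,4R)-4-[4-(benzyloxy)-3-methoxybenzyl]-2-[3,4-bis(benzyloxy)phenyl]oxolan-3-yl]methanol
Product: 22 [(2S,3R,4R)-4-[4-(benzyloxy)-3-methoxybenzyl]-2-[3,4-bis(benzyloxy)phenyl]oxolan-3-yl]methyl acetate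
Conditions: Ac2O, pyridine, DMAP (cat.), CH2Cl2, 0 °C
Reagents that add atoms: acetic anhydride, CC(=O)OC(C)=O
Why: DMAP-catalysed acetylation of the only free hydroxyl group, carried out while all three phenols are still benzylated.

Step 14
Reactants: 22 [(2S,3R,4R)-4-[4-(benzyloxy)-3-methoxybenzyl]-2-[3,4-bis(benzyloxy)phenyl]oxolan-3-yl]methyl acetate
Product: 23 [(2S,3R,4R)-2-(3,4-dihydroxyphenyl)-4-(4-hydroxy-3-methoxybenzyl)oxolan-3-yl]methyl acetate
Conditions: H2 (1 atm), 10% Pd/C, EtOAc, rt, stopped at complete debenzylation
Reagents that add atoms: none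
Why: Hydrogenolysis of aryl benzyl ethers under neutral conditions, which is normally much faster than cleavage of a dialkyl benzylic ether such as C2–O1; the acetate is inert, and neutral, degassed work-up protects the free catechol.

## Compound list

1 | methyl furan-2-carboxylate | COC(=O)c1ccco1 | starting material
2 | ethyl diazoacetate | CCOC(=O)C=[N+]=[N-] | starting material
3 | 6-ethyl 3-methyl (1R,5R,6R)-2-oxabicyclo[3.1.0]hex-3-ene-3,6-dicarboxylate | CCOC(=O)[C@H]1[C@@H]2OC(C(=O)OC)=C[C@H]12 | intermediate
4 | methyl (1R,2R,3R)-2-(ethoxycarbonyl)-3-formylcyclopropyl oxalate | CCOC(=O)[C@H]1[C@H](OC(=O)C(=O)OC)[C@@H]1C=O | intermediate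
5 | 4-bromo-1,2-bis(benzyloxy)benzene | Brc1ccc(OCc2ccccc2)c(OCc2ccccc2)c1 | starting material
6 | [3,4-bis(benzyloxy)phenyl]lithium | [Li]c1ccc(OCc2ccccc2)c(OCc2ccccc2)c1 | intermediate (not isolated)
7 | [3,4-bis(benzyloxy)phenyl]titanium triisopropoxide | CC(C)O[Ti](OC(C)C)(OC(C)C)c1ccc(OCc2ccccc2)c(OCc2ccccc2)c1 | intermediate (not isolated)
8 | ethyl (1R,2S,3R)-2-{(S)-[3,4-bis(benzyloxy)phenyl](hydroxy)methyl}-3-[(methoxyoxalyl)oxy]cyclopropane-1-carboxylate | CCOC(=O)[C@H]1[C@H](OC(=O)C(=O)OC)[C@@H]1[C@H](O)c1ccc(OCc2ccccc2)c(OCc2ccccc2)c1 | intermediate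
9 | ethyl (1R,2R,3R)-2-{(S)-[3,4-bis(benzyloxy)phenyl](hydroxy)methyl}-3-hydroxycyclopropane-1-carboxylate | CCOC(=O)[C@H]1[C@H](O)[C@@H]1[C@H](O)c1ccc(OCc2ccccc2)c(OCc2ccccc2)c1 | intermediate (not isolated)
10 | ethyl (3S,4S)-4-[3,4-bis(benzyloxy)phenyl]-3-formyl-4-hydroxybutanoate | CCOC(=O)C[C@H](C=O)[C@H](O)c1ccc(OCc2ccccc2)c(OCc2ccccc2)c1 | intermediate (not isolated)
11 | (2S,3S)-2-[3,4-bis(benzyloxy)phenyl]-5-oxooxolane-3-carbaldehyde | O=C1C[C@H](C=O)[C@@H](c2ccc(OCc3ccccc3)c(OCc3ccccc3)c2)O1 | intermediate
12 | (4R,5S)-5-[3,4-bis(benzyloxy)phenyl]-4-(hydroxymethyl)oxolan-2-one | O=C1C[C@H](CO)[C@@H](c2ccc(OCc3ccccc3)c(OCc3ccccc3)c2)O1 | intermediate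
13 | (4R,5S)-5-[3,4-bis(benzyloxy)phenyl]-4-{[(tert-butyldiphenylsilyl)oxy]methyl}oxolan-2-one | O=C1C[C@H](CO[Si](c2ccccc2)(c2ccccc2)C(C)(C)C)[C@@H](c2ccc(OCc3ccccc3)c(OCc3ccccc3)c2)O1 | intermediate
14 | 4-(benzyloxy)-3-methoxybenzaldehyde | COc1cc(C=O)ccc1OCc1ccccc1 | starting material
15 | (3R,4R,5S)-3-{[4-(benzyloxy)-3-methoxyphenyl](hydroxy)methyl}-5-[3,4-bis(benzyloxy)phenyl]-4-{[(tert-butyldiphenylsilyl)oxy]methyl}oxolan-2-one, both carbinol epimers | O=C1O[C@H](c2ccc(OCc3ccccc3)c(OCc3ccccc3)c2)[C@@H](CO[Si](c2ccccc2)(c2ccccc2)C(C)(C)C)[C@@H]1C(O)c1ccc(OCc2ccccc2)c(OC)c1 | intermediate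
16 | methanesulfonate of 15, both epimers | O=C1O[C@H](c2ccc(OCc3ccccc3)c(OCc3ccccc3)c2)[C@@H](CO[Si](c2ccccc2)(c2ccccc2)C(C)(C)C)[C@@H]1C(OS(C)(=O)=O)c1ccc(OCc2ccccc2)c(OC)c1 | intermediate (not isolated)
17 | (3E,4R,5S)-3-[4-(benzyloxy)-3-methoxybenzylidene]-5-[3,4-bis(benzyloxy)phenyl]-4-{[(tert-butyldiphenylsilyl)oxy]methyl}oxolan-2-one | O=C1O[C@H](c2ccc(OCc3ccccc3)c(OCc3ccccc3)c2)[C@@H](CO[Si](c2ccccc2)(c2ccccc2)C(C)(C)C)/C1=C\c1ccc(OCc2ccccc2)c(OC)c1 | intermediate
18 | (3R,4R,5S)-3-[4-(benzyloxy)-3-methoxybenzyl]-5-[3,4-bis(benzyloxy)phenyl]-4-{[(tert-butyldiphenylsilyl)oxy]methyl}oxolan-2-one | COc1cc(C[C@H]2C(=O)O[C@H](c3ccc(OCc4ccccc4)c(OCc4ccccc4)c3)[C@H]2CO[Si](c2ccccc2)(c2ccccc2)C(C)(C)C)ccc1OCc1ccccc1 | intermediate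
19 | (3R,4R,5S)-3-[4-(benzyloxy)-3-methoxybenzyl]-5-[3,4-bis(benzyloxy)phenyl]-4-{[(tert-butyldiphenylsilyl)oxy]methyl}oxolan-2-ol, both anomers | COc1cc(C[C@H]2C(O)O[C@H](c3ccc(OCc4ccccc4)c(OCc4ccccc4)c3)[C@H]2CO[Si](c2ccccc2)(c2ccccc2)C(C)(C)C)ccc1OCc1ccccc1 | intermediate
20 | {[(2S,3R,4R)-4-[4-(benzyloxy)-3-methoxybenzyl]-2-[3,4-bis(benzyloxy)phenyl]oxolan-3-yl]methoxy}(tert-butyl)diphenylsilane | COc1cc(C[C@H]2CO[C@H](c3ccc(OCc4ccccc4)c(OCc4ccccc4)c3)[C@H]2CO[Si](c2ccccc2)(c2ccccc2)C(C)(C)C)ccc1OCc1ccccc1 | intermediate
21 | [(2S,3R,4R)-4-[4-(benzyloxy)-3-methoxybenzyl]-2-[3,4-bis(benzyloxy)phenyl]oxolan-3-yl]methanol | COc1cc(C[C@H]2CO[C@H](c3ccc(OCc4ccccc4)c(OCc4ccccc4)c3)[C@H]2CO)ccc1OCc1ccccc1 | intermediate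
22 | [(2S,3R,4R)-4-[4-(benzyloxy)-3-methoxybenzyl]-2-[3,4-bis(benzyloxy)phenyl]oxolan-3-yl]methyl acetate | COc1cc(C[C@H]2CO[C@H](c3ccc(OCc4ccccc4)c(OCc4ccccc4)c3)[C@H]2COC(C)=O)ccc1OCc1ccccc1 | intermediate
23 | [(2S,3R,4R)-2-(3,4-dihydroxyphenyl)-4-(4-hydroxy-3-methoxybenzyl)oxolan-3-yl]methyl acetate | COc1cc(C[C@H]2CO[C@H](c3ccc(O)c(O)c3)[C@H]2COC(C)=O)ccc1O | target

## Step count and risks

Total: 14 steps. Longest linear sequence: 14 steps, from 1 to 23. The aryl bromide 5 and the aldehyde 14 enter as purchased materials.

**Step 4 (key step).** The cascade passes through a β-hydroxy aldehyde (10) and ends in a β-acyloxy aldehyde (11) whose β-carbon is benzylic to an electron-rich ring. Retro-aldol loss of the aryl aldehyde before lactonisation, or base-induced β-elimination of the lactone oxygen afterwards, could consume material.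
- Fallback (from 8, back at 13): 8 is treated with NaBH4 in MeOH at −20 °C. Methoxide strips the oxalate, and the hydride reduces the aldehyde as soon as the cyclopropane opens, so no sensitive aldehyde persists.
- A cold acidic quench should give ethyl (3R,4S)-4-[3,4-bis(benzyloxy)phenyl]-4-hydroxy-3-(hydroxymethyl)butanoate F1.
- Selective silylation of its primary hydroxyl (TBDPSCl, imidazole) gives ethyl (3R,4S)-4-[3,4-bis(benzyloxy)phenyl]-3-{[(tert-butyldiphenylsilyl)oxy]methyl}-4-hydroxybutanoate F2.
- Only the benzylic hydroxyl then remains to lactonise (PPTS, toluene, 60 °C). The same O1–C5 bond closes, now at the alcohol oxidation level, and gives 13.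

**Step 3.** Incomplete facial selectivity in the aryl addition is the main concern. The minor carbinol epimer would, after the cascade and equilibration, become the enantiomer of 11 and erode optical purity. Competing attack on the oxalate is a lesser concern.
- Fallback (from 8 as its carbinol mixture, back at 8): Dess–Martin oxidation gives ethyl (1R,2R,3R)-2-[3,4-bis(benzyloxy)benzoyl]-3-[(methoxyoxalyl)oxy]cyclopropane-1-carboxylate F3.
- Noyori asymmetric transfer hydrogenation of this aryl ketone (RuCl(p-cymene)[(S,S)-TsDPEN], HCO2H/Et3N) then sets the (S)-carbinol by reagent control.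

**Step 9.** The C5 aryl group of the lactone lies on the face from which hydrogen must come, so facial discrimination may be incomplete. Partial loss of benzyl ethers or arene saturation on the catalyst is also possible.
- Fallback (from 13, back at 18): the enolate of 13 (LiN(SiMe3)2, THF, −78 °C) is alkylated with 4-(benzyloxy)-3-methoxybenzyl bromide. This gives the trans lactone (3S,4R,5S)-3-[4-(benzyloxy)-3-methoxybenzyl]-5-[3,4-bis(benzyloxy)phenyl]-4-{[(tert-butyldiphenylsilyl)oxy]methyl}oxolan-2-one F4.
- F4 is re-enolised (KN(SiMe3)2, −78 °C) and protonated kinetically with a hindered phenol anti to the silyloxymethyl group. This inverts the α-centre to the cis lactone 18 without hydrogen gas.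

**Step 11.** BF3 may ionise the benzylic C2–O1 bond as well as the lactol. That would cause epimerisation at C2 or reductive ring opening.
- Fallback (from 18, back at 20): LiAlH4 reduction gives (1S,2R,3R)-3-[4-(benzyloxy)-3-methoxybenzyl]-1-[3,4-bis(benzyloxy)phenyl]-2-{[(tert-butyldiphenylsilyl)oxy]methyl}butane-1,4-diol F5.
- Selective sulfonylation of the primary hydroxyl (TsCl, pyridine, 0 °C) gives the mono-tosylate F6.
- NaH in THF closes the ring by SN2 attack of the benzylic alkoxide on the primary carbon. The C2 stereocentre is never ionised.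

**Step 14.** Hydrogenolysis may continue from the benzyl ethers to the benzylic C2–O1 bond and open the ring.
- Fallback (from 22, directly to 23): Lewis-acid debenzylation with BCl3 and pentamethylbenzene as benzyl-cation scavenger in CH2Cl2 at −78 °C. This removes aryl benzyl ethers without hydrogen and leaves the acetate in place.

## Further compounds

F1 | step 4 | ethyl (3R,4S)-4-[3,4-bis(benzyloxy)phenyl]-4-hydroxy-3-(hydroxymethyl)butanoate | CCOC(=O)C[C@H](CO)[C@H](O)c1ccc(OCc2ccccc2)c(OCc2ccccc2)c1
F2 | step 4 | ethyl (3R,4S)-4-[3,4-bis(benzyloxy)phenyl]-3-{[(tert-butyldiphenylsilyl)oxy]methyl}-4-hydroxybutanoate | CCOC(=O)C[C@H](CO[Si](c1ccccc1)(c1ccccc1)C(C)(C)C)[C@H](O)c1ccc(OCc2ccccc2)c(OCc2ccccc2)c1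
F3 | step 3 | ethyl (1R,2R,3R)-2-[3,4-bis(benzyloxy)benzoyl]-3-[(methoxyoxalyl)oxy]cyclopropane-1-carboxylate | CCOC(=O)[C@H]1[C@H](OC(=O)C(=O)OC)[C@@H]1C(=O)c1ccc(OCc2ccccc2)c(OCc2ccccc2)c1
F4 | step 9 | (3S,4R,5S)-3-[4-(benzyloxy)-3-methoxybenzyl]-5-[3,4-bis(benzyloxy)phenyl]-4-{[(tert-butyldiphenylsilyl)oxy]methyl}oxolan-2-one | COc1cc(C[C@@H]2C(=O)O[C@H](c3ccc(OCc4ccccc4)c(OCc4ccccc4)c3)[C@H]2CO[Si](c2ccccc2)(c2ccccc2)C(C)(C)C)ccc1OCc1ccccc1
F5 | step 11 | (1S,2R,3R)-3-[4-(benzyloxy)-3-methoxybenzyl]-1-[3,4-bis(benzyloxy)phenyl]-2-{[(tert-butyldiphenylsilyl)oxy]methyl}butane-1,4-diol | COc1cc(C[C@@H](CO)[C@H](CO[Si](c2ccccc2)(c2ccccc2)C(C)(C)C)[C@H](O)c2ccc(OCc3ccccc3)c(OCc3ccccc3)c2)ccc1OCc1ccccc1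
F6 | step 11 | (2R,3R,4S)-2-[4-(benzyloxy)-3-methoxybenzyl]-4-[3,4-bis(benzyloxy)phenyl]-3-{[(tert-butyldiphenylsilyl)oxy]methyl}-4-hydroxybutyl 4-methylbenzenesulfonate | COc1cc(C[C@@H](COS(=O)(=O)c2ccc(C)cc2)[C@H](CO[Si](c2ccccc2)(c2ccccc2)C(C)(C)C)[C@H](O)c2ccc(OCc3ccccc3)c(OCc3ccccc3)c2)ccc1OCc1ccccc1
F0 | step 14 | none | none
A1 | alternative 1 | [(2S,3R,4R)-2-(3,4-dihydroxyphenyl)-4-(4-hydroxy-3-methoxybenzyl)oxolan-3-yl]methanol | COc1cc(C[C@H]2CO[C@H](c3ccc(O)c(O)c3)[C@H]2CO)ccc1O
A2 | alternative 1 | (2R,3R)-2-(3,4-dihydroxybenzyl)-3-(4-hydroxy-3-methoxybenzyl)butane-1,4-diol | COc1cc(C[C@@H](CO)[C@H](CO)Cc2ccc(O)c(O)c2)ccc1O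
A3 | alternative 1 | para-quinone methide of A2 (3-hydroxy-4-oxocyclohexa-2,5-dien-1-ylidene at the benzylic carbon) | COc1cc(C[C@@H](CO)[C@H](CO)C=C2C=CC(=O)C(O)=C2)ccc1O
A4 | alternative 2 | trans-2-[3,4-bis(benzyloxy)phenyl]-4-[4-(benzyloxy)-3-methoxybenzyl]-3-{[(tert-butyldimethylsilyl)oxy]methyl}-2,3-dihydrofuran | COc1cc(CC2=CO[C@H](c3ccc(OCc4ccccc4)c(OCc4ccccc4)c3)[C@H]2CO[Si](C)(C)C(C)(C)C)ccc1OCc1ccccc1
A5 | alternative 2 | (Z)-2-[4-(benzyloxy)-3-methoxybenzyl]-4-[(tert-butyldimethylsilyl)oxy]but-2-enal | O=C/C(Cc1ccc(OCc2ccccc2)c(OC)c1)=C\CO[Si](C)(C)C(C)(C)C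
A6 | alternative 2 | [3,4-bis(benzyloxy)phenyl]diazomethane | [N-]=[N+]=Cc1ccc(OCc2ccccc2)c(OCc2ccccc2)c1
A7 | alternative 3 | cis-fused 6-[3,4-bis(benzyloxy)phenyl]-4-menthyloxy-3,7-dioxabicyclo[3.3.0]octan-2-one, aryl exo | O=C1O[C@H](O[C@H]3C[C@@H](C)CC[C@@H]3C(C)C)[C@H]2CO[C@H](c3ccc(OCc4ccccc4)c(OCc4ccccc4)c3)[C@@H]12
A8 | alternative 3 | (5S)-5-{[(1S,2R,5S)-2-isopropyl-5-methylcyclohexyl]oxy}furan-2(5H)-one | O=C1O[C@H](O[C@H]2C[C@@H](C)CC[C@@H]2C(C)C)C=C1
A9 | alternative 3 | {[3,4-bis(benzyloxy)phenyl](chloromethoxy)methyl}trimethylsilane | C[Si](C)(C)C(OCCl)c1ccc(OCc2ccccc2)c(OCc2ccccc2)c1
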